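**Plan**

1. Numbering used throughout (undec-9-enoic acid): C1 = free CO2H, C2 = its α-stereocentre, C3–C5 = the three CH2 groups, C6 = stereocentre bearing CO2Me.
2. Retrosynthesis: C6–CO2Me ⇒ C6–CH2OH; C4–C5 ⇒ (E)-alkene; cut C2–C3 by a [3,3] shift ⇒ allylic ester 19; cut the ester C–O ⇒ alcohol 13 + acid 18; cut C5–C6 by an aldol ⇒ imide 7 + acrolein.
3. Enabling feature: the free acid C1 with its α-stereocentre C2 and the unfunctionalised C3–C4–C5 chain becomes a γ,δ-unsaturated acid once a C4=C5 alkene is written in, which is the retron of an ester enolate Claisen rearrangement. C5 is next to C6, so the allylic C5–O carbinol that the rearrangement needs is the β-hydroxyl of an acrolein aldol adduct of the C6 acyl unit.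
4. Forward order: the Evans aldol joins C5–C6; reduction and silylation park C6 at the alcohol level; esterification with 18 tethers the halves through C5–O; the Ireland–Claisen rearrangement moves the link from C5–O to C2–C3; diimide saturates C4=C5; C6 is then oxidised to the methyl ester. No ring is formed.
5. Stereochemistry: C6 and the C5 carbinol centre both come from the (S)-4-benzyloxazolidin-2-one aldol. The C5 centre is consumed and relayed to C2 through the chair transition state of the [3,3] shift, with the enolate geometry as the second control element, so one auxiliary sets the remote 1,5-pair.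

Key step: step 9

Remark on the chemistry: Wittig product 17 may contain some (E) isomer; this is without consequence because step 7 saturates the alkene.

**Route**

Step 1
Reactants: 1 (4-carboxybutyl)triphenylphosphonium bromide; 2 acetone
Product: 4 6-methylhept-5-enoic acid, via phosphonium ylide 3 (not isolated)
Conditions: NaN(SiMe3)2 (2.1 equiv), THF, 0 °C; then acetone (excess), −78 °C → rt; 1 M HCl work-up
Reagents that add atoms: none
Why: Wittig olefination, in which the non-stabilised ylide 3 (formed after the carboxylic acid has been deprotonated) should add to acetone and collapse through the oxaphosphetane to a trisubstituted alkene that has no geometry to control.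

Step 2
Reactants: 4 6-methylhept-5-enoic acid; 5 (S)-4-benzyloxazolidin-2-one
Product: 7 (S)-4-benzyl-3-(6-methylhept-5-enoyl)oxazolidin-2-one, via mixed anhydride 6 (not isolated)
Conditions: t-BuCOCl, Et3N, THF, −20 °C; then LiCl, 5, −20 °C → rt
Reagents that add atoms: none
Why: N-acylation of the oxazolidinone through the pivalic mixed anhydride should occur at the less hindered carbonyl group of 6 and installs the auxiliary that later sets C6.

Step 3
Reactants: 7 (S)-4-benzyl-3-(6-methylhept-5-enoyl)oxazolidin-2-one; 8 acrolein
Product: 11 (S)-4-benzyl-3-[(2S,3R)-3-hydroxy-2-(4-methylpent-3-en-1-yl)pent-4-enoyl]oxazolidin-2-one, via boron enolate 9 (not isolated), via boron aldolate 10 (not isolated)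
Conditions: Bu2BOTf, iPr2NEt, CH2Cl2, 0 °C; then acrolein, −78 → 0 °C; pH 7 phosphate buffer, MeOH, 30% H2O2, 0 °C
Reagents that add atoms: none
Why: Evans syn-aldol reaction, in which the (Z)-boron enolate 9 adds 1,2 to acrolein through a closed Zimmerman–Traxler chair on the enolate face opposite the benzyl group, which should set the later C6 and the allylic carbinol centre together as the (2S,3R) syn pair.

Step 4
Reactants: 11 (S)-4-benzyl-3-[(2S,3R)-3-hydroxy-2-(4-methylpent-3-en-1-yl)pent-4-enoyl]oxazolidin-2-one
Product: 12 (2R,3R)-2-(4-methylpent-3-en-1-yl)pent-4-ene-1,3-diol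
Conditions: LiBH4, THF, 0 °C → rt; aqueous NaOH work-up
Reagents that add atoms: none
Why: Reductive cleavage of the N-acyl oxazolidinone by LiBH4 should give the primary alcohol without touching the alkenes or the stereocentres, and stores C6 at the alcohol oxidation level, where its hydrogen is not acidic and no second carbonyl group enters the key step.

Step 5
Reactants: 12 (2R,3R)-2-(4-methylpent-3-en-1-yl)pent-4-ene-1,3-diol
Product: 13 (3R,4R)-8-methyl-4-{[(triethylsilyl)oxy]methyl}nona-1,7-dien-3-ol
Conditions: Et3SiCl (1.05 equiv), imidazole, CH2Cl2, −78 °C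
Reagents that add atoms: chlorotriethylsilane, CC[Si](Cl)(CC)CC
Why: Silylation discriminates on steric grounds, so the primary hydroxyl should react well before the secondary allylic hydroxyl that is flanked by the branched carbon.

Step 6
Reactants: 14 furan-3-carbaldehyde; 15 (3-carboxypropyl)triphenylphosphonium bromide
Product: 17 (Z)-5-(furan-3-yl)pent-4-enoic acid, via phosphonium ylide 16 (not isolated)
Conditions: NaN(SiMe3)2 (2.1 equiv), THF, 0 °C; then 14, −78 °C → rt; 1 M HCl work-up (to pH 3)
Reagents that add atoms: none
Why: Wittig olefination of the aldehyde with the non-stabilised carboxylate ylide 16 should give mainly the (Z)-alkene and delivers the five-carbon acid chain on the furan in one operation.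

Step 7
Reactants: 17 (Z)-5-(furan-3-yl)pent-4-enoic acid
Product: 18 5-(furan-3-yl)pentanoic acid
Conditions: H2 (1 atm), RhCl(PPh3)3 (5 mol %), benzene–EtOH, rt
Reagents that add atoms: none
Why: Homogeneous hydrogenation with RhCl(PPh3)3 should saturate the disubstituted alkene and leave the aromatic furan untouched.

Step 8
Reactants: 13 (3R,4R)-8-methyl-4-{[(triethylsilyl)oxy]methyl}nona-1,7-dien-3-ol; 18 5-(furan-3-yl)pentanoic acid
Product: 19 (3R,4R)-8-methyl-4-{[(triethylsilyl)oxy]methyl}nona-1,7-dien-3-yl 5-(furan-3-yl)pentanoate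
Conditions: DCC, DMAP (0.2 equiv), CH2Cl2, 0 °C → rt
Reagents that add atoms: none
Why: Steglich esterification (carbodiimide activation with DMAP as acyl-transfer catalyst) should acylate the hindered secondary allylic alcohol under neutral conditions without allylic transposition or loss of the silyl ether.

Step 9
Reactants: 19 (3R,4R)-8-methyl-4-{[(triethylsilyl)oxy]methyl}nona-1,7-dien-3-yl 5-(furan-3-yl)pentanoate
Product: 24 (2R,4E,6S)-2-[3-(furan-3-yl)propyl]-6-(hydroxymethyl)-10-methylundeca-4,9-dienoic acid, via lithium enolate 20 (not isolated), via silyl ketene acetal 21 (not isolated), via trimethylsilyl ester 22 (not isolated), via silyl ether acid 23 (not isolated)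
Conditions: LiN(iPr)2 (1.2 equiv), THF, −78 °C, no polar cosolvent; Me3SiCl–Et3N, −78 °C → rt, then 50 °C; 1 M HCl, THF, 0 °C → rt
Reagents that add atoms: none
Why: Kinetic deprotonation of the pentanoate α-CH2 in THF through the closed Ireland transition state should give enolate 20 with the furylpropyl chain trans to O–Li, which Me3SiCl fixes as the (E)-silyl ketene acetal 21 (chain cis to the allylic oxygen). On warming, 21 should undergo the concerted suprafacial [3,3]-sigmatropic shift of an Ireland–Claisen rearrangement, the closest known reaction type being the chirality-transferring ester enolate Claisen rearrangement of esters of secondary 1-alken-3-ols. No ring is closed: the C2–C3 bond forms between the enolate carbon and the terminal vinyl carbon through a six-membered chair transition state in which the branched substituent of the carbinol carbon (the future C6) is equatorial, which also gives the (4E)-alkene. The new stereocentre C2 is controlled by the (R) configuration of the C–O carbon, which is destroyed in the process, together with the ketene acetal geometry: the chain of 21 is axial in that chair, so the vinyl terminus should add to the face of the enolate carbon that gives the configuration of the target at C2 (formally 2R in 24 because the alkene changes the priorities, 2S after step 10). The step needs site-selective enolisation and a single enolate geometry, and the substrate secures the first because the acyl CH2 is the only acidic C–H: with C6 held as a silyl ether, neither β-elimination nor Dieckmann-type attack on a second carbonyl group can compete, and C6 cannot epimerise. Acidic work-up cleaves the silyl ester and then the triethylsilyl ether, so the carboxylic acid that the target carries free is delivered directly.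

Step 10
Reactants: 24 (2R,4E,6S)-2-[3-(furan-3-yl)propyl]-6-(hydroxymethyl)-10-methylundeca-4,9-dienoic acid
Product: 25 (2S,6R)-2-[3-(furan-3-yl)propyl]-6-(hydroxymethyl)-10-methylundec-9-enoic acid
Conditions: 2-nitrobenzenesulfonylhydrazide, Et3N, CH2Cl2, rt (added in portions until the disubstituted alkene is consumed)
Reagents that add atoms: none
Why: Diimide reduction transfers two hydrogens in a concerted syn fashion at a rate that falls steeply with alkene substitution, so the 1,2-disubstituted alkene should be saturated while the trisubstituted alkene and the furan are kept; it is placed before the oxidation so that C6 never carries a carbonyl group and an adjacent alkene at the same time.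

Step 11
Reactants: 25 (2S,6R)-2-[3-(furan-3-yl)propyl]-6-(hydroxymethyl)-10-methylundec-9-enoic acid
Product: 26 (2S,6R)-6-formyl-2-[3-(furan-3-yl)propyl]-10-methylundec-9-enoic acid
Conditions: Dess–Martin periodinane, CH2Cl2, 0 °C → rt; used directly in step 12
Reagents that add atoms: none
Why: Dess–Martin oxidation should convert the primary alcohol into the aldehyde under near-neutral conditions that tolerate the free acid, the furan and the alkene and should not epimerise the α-stereocentre.

Step 12
Reactants: 26 (2S,6R)-6-formyl-2-[3-(furan-3-yl)propyl]-10-methylundec-9-enoic acid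
Product: 27 (2S,6R)-2-[3-(furan-3-yl)propyl]-6-(methoxycarbonyl)-10-methylundec-9-enoic acid
Conditions: (C5H5NH)2Cr2O7 (6 equiv), MeOH (6 equiv), dry DMF, rt
Reagents that add atoms: methanol, CO
Why: Oxidative esterification, in which the aldehyde forms a methyl hemiacetal that the dichromate oxidises to the methyl ester while the free carboxylic acid cannot be esterified under these non-acidic conditions, so the two carboxyl groups should be differentiated without a protecting group.

**Compound list**

1 | (4-carboxybutyl)triphenylphosphonium bromide | OC(=O)CCCC[P+](c1ccccc1)(c1ccccc1)c1ccccc1.[Br-] | starting material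
2 | acetone | CC(C)=O | starting material
3 | sodium 5-(triphenylphosphoranylidene)pentanoate | [Na+].[O-]C(=O)CCCC=P(c1ccccc1)(c1ccccc1)c1ccccc1 | intermediate
4 | 6-methylhept-5-enoic acid | CC(C)=CCCCC(=O)O | intermediate
5 | (S)-4-benzyloxazolidin-2-one | O=C1N[C@@H](Cc2ccccc2)CO1 | starting material
6 | 6-methylhept-5-enoic pivalic anhydride | CC(C)=CCCCC(=O)OC(=O)C(C)(C)C | intermediate
7 | (S)-4-benzyl-3-(6-methylhept-5-enoyl)oxazolidin-2-one | CC(C)=CCCCC(=O)N1[C@@H](Cc2ccccc2)COC1=O | intermediate
8 | acrolein | C=CC=O | starting material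
9 | dibutylboron (Z)-enolate of 7 | CCCCB(CCCC)O/C(=C\CCC=C(C)C)N1[C@@H](Cc2ccccc2)COC1=O | intermediate
10 | dibutylboron aldolate of 11 | O=C(N1[C@@H](Cc2ccccc2)COC1=O)[C@@H](CCC=C(C)C)[C@H](OB(CCCC)CCCC)C=C | intermediate
11 | (S)-4-benzyl-3-[(2S,3R)-3-hydroxy-2-(4-methylpent-3-en-1-yl)pent-4-enoyl]oxazolidin-2-one | O=C(N1[C@@H](Cc2ccccc2)COC1=O)[C@@H](CCC=C(C)C)[C@H](O)C=C | intermediate
12 | (2R,3R)-2-(4-methylpent-3-en-1-yl)pent-4-ene-1,3-diol | OC[C@@H](CCC=C(C)C)[C@H](O)C=C | intermediate
13 | (3R,4R)-8-methyl-4-{[(triethylsilyl)oxy]methyl}nona-1,7-dien-3-ol | CC[Si](CC)(CC)OC[C@@H](CCC=C(C)C)[C@H](O)C=C | intermediate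
14 | furan-3-carbaldehyde | O=Cc1ccoc1 | starting material
15 | (3-carboxypropyl)triphenylphosphonium bromide | OC(=O)CCC[P+](c1ccccc1)(c1ccccc1)c1ccccc1.[Br-] | starting material
16 | sodium 4-(triphenylphosphoranylidene)butanoate | [Na+].[O-]C(=O)CCC=P(c1ccccc1)(c1ccccc1)c1ccccc1 | intermediate
17 | (Z)-5-(furan-3-yl)pent-4-enoic acid | OC(=O)CC/C=C\c1ccoc1 | intermediate
18 | 5-(furan-3-yl)pentanoic acid | OC(=O)CCCCc1ccoc1 | intermediate
19 | (3R,4R)-8-methyl-4-{[(triethylsilyl)oxy]methyl}nona-1,7-dien-3-yl 5-(furan-3-yl)pentanoate | CC[Si](CC)(CC)OC[C@@H](CCC=C(C)C)[C@H](OC(=O)CCCCc1ccoc1)C=C | intermediate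
20 | lithium enolate of 19 (side chain trans to O–Li) | [Li]O/C(=C/CCCc1ccoc1)O[C@H](C=C)[C@@H](CO[Si](CC)(CC)CC)CCC=C(C)C | intermediate
21 | (E)-trimethylsilyl ketene acetal of 19 | C[Si](C)(C)O/C(=C/CCCc1ccoc1)O[C@H](C=C)[C@@H](CO[Si](CC)(CC)CC)CCC=C(C)C | intermediate
22 | trimethylsilyl (2R,4E,6S)-2-[3-(furan-3-yl)propyl]-10-methyl-6-{[(triethylsilyl)oxy]methyl}undeca-4,9-dienoate | C[Si](C)(C)OC(=O)[C@H](CCCc1ccoc1)C/C=C/[C@@H](CO[Si](CC)(CC)CC)CCC=C(C)C | intermediate
23 | (2R,4E,6S)-2-[3-(furan-3-yl)propyl]-10-methyl-6-{[(triethylsilyl)oxy]methyl}undeca-4,9-dienoic acid | OC(=O)[C@H](CCCc1ccoc1)C/C=C/[C@@H](CO[Si](CC)(CC)CC)CCC=C(C)C | intermediate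
24 | (2R,4E,6S)-2-[3-(furan-3-yl)propyl]-6-(hydroxymethyl)-10-methylundeca-4,9-dienoic acid | OC(=O)[C@H](CCCc1ccoc1)C/C=C/[C@@H](CO)CCC=C(C)C | intermediate
25 | (2S,6R)-2-[3-(furan-3-yl)propyl]-6-(hydroxymethyl)-10-methylundec-9-enoic acid | OC(=O)[C@H](CCCc1ccoc1)CCC[C@@H](CO)CCC=C(C)C | intermediate
26 | (2S,6R)-6-formyl-2-[3-(furan-3-yl)propyl]-10-methylundec-9-enoic acid | OC(=O)[C@H](CCCc1ccoc1)CCC[C@@H](C=O)CCC=C(C)C | intermediate
27 | (2S,6R)-2-[3-(furan-3-yl)propyl]-6-(methoxycarbonyl)-10-methylundec-9-enoic acid | COC(=O)[C@@H](CCC=C(C)C)CCC[C@@H](CCCc1ccoc1)C(=O)O | target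

**Step count and risks**

Total step count: 12. Longest linear sequence: 10 steps (steps 1–5 and 8–12, from 1).

Steps most likely to fail:

Step 9. Enolate geometry may be incompletely controlled, or part of the material may react through a boat. Either would erode the configuration at C2 and give a remote diastereomer that is hard to remove. The fallback makes the same C2–C3 bond by auxiliary-controlled enolate alkylation; it sets out from 13, 18 and 5 and rejoins the route at 24. Alcohol 13 is treated with PBr3 (Et2O, −10 °C), which should give, with allylic transposition, the primary bromide triethyl{[(2S,3E)-5-bromo-2-(4-methylpent-3-en-1-yl)pent-3-en-1-yl]oxy}silane F1. Acid 18 is coupled with oxazolidinone 5 (DCC, DMAP, CH2Cl2) to give (S)-4-benzyl-3-[5-(furan-3-yl)pentanoyl]oxazolidin-2-one F2. Deprotonation of F2 with NaN(SiMe3)2 (THF, −78 °C) should give the sodium (Z)-enolate of F2 F3, which is alkylated by F1 on the face opposite the benzyl group to give (S)-4-benzyl-3-[(2R,4E,6S)-2-[3-(furan-3-yl)propyl]-10-methyl-6-{[(triethylsilyl)oxy]methyl}undeca-4,9-dienoyl]oxazolidin-2-one F4. LiOH/H2O2 (THF–H2O, 0 °C) then releases silyl ether acid 23, and 1 M HCl gives 24.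

Step 12. The aldehyde hydrate may be over-oxidised to the diacid, or slow hemiacetal oxidation may allow epimerisation at C6. The fallback differentiates the two carboxyl groups by protection; it sets out from 25 and rejoins at 27. The acid of 25 is alkylated (allyl bromide, K2CO3, DMF) to give allyl (2S,6R)-2-[3-(furan-3-yl)propyl]-6-(hydroxymethyl)-10-methylundec-9-enoate F5. Oxidation of the alcohol to the acid with (C5H5NH)2Cr2O7 in wet DMF should give allyl (2S,6R)-6-carboxy-2-[3-(furan-3-yl)propyl]-10-methylundec-9-enoate F6. Methylation with Me3SiCHN2 (MeOH–toluene) gives allyl (2S,6R)-2-[3-(furan-3-yl)propyl]-6-(methoxycarbonyl)-10-methylundec-9-enoate F7. Allyl transfer to morpholine with Pd(PPh3)4 (THF, rt) then frees the acid 27.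

Step 10. Chemoselectivity may be lost, with partial saturation of the trisubstituted alkene. The fallback replaces rate discrimination by substrate direction; it sets out from 24 and rejoins at 25 without a new compound. Hydrogenation of 24 with the cationic complex [Rh(nbd)(dppb)]BF4 under H2 in CH2Cl2 should be delivered to the C4=C5 alkene by the homoallylic hydroxyl and the carboxyl group, which bind the metal next to that alkene only.

**Further compounds**

F1 | step 9 | triethyl{[(2S,3E)-5-bromo-2-(4-methylpent-3-en-1-yl)pent-3-en-1-yl]oxy}silane | BrC/C=C/[C@@H](CO[Si](CC)(CC)CC)CCC=C(C)C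
F2 | step 9 | (S)-4-benzyl-3-[5-(furan-3-yl)pentanoyl]oxazolidin-2-one | O=C(CCCCc1ccoc1)N1[C@@H](Cc2ccccc2)COC1=O
F3 | step 9 | sodium (Z)-enolate of F2 | [Na]O/C(=C\CCCc1ccoc1)N1[C@@H](Cc2ccccc2)COC1=O
F4 | step 9 | (S)-4-benzyl-3-[(2R,4E,6S)-2-[3-(furan-3-yl)propyl]-10-methyl-6-{[(triethylsilyl)oxy]methyl}undeca-4,9-dienoyl]oxazolidin-2-one | O=C([C@H](CCCc1ccoc1)C/C=C/[C@@H](CO[Si](CC)(CC)CC)CCC=C(C)C)N1[C@@H](Cc2ccccc2)COC1=O
F5 | step 12 | allyl (2S,6R)-2-[3-(furan-3-yl)propyl]-6-(hydroxymethyl)-10-methylundec-9-enoate | C=CCOC(=O)[C@H](CCCc1ccoc1)CCC[C@@H](CO)CCC=C(C)C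
F6 | step 12 | allyl (2S,6R)-6-carboxy-2-[3-(furan-3-yl)propyl]-10-methylundec-9-enoate | C=CCOC(=O)[C@H](CCCc1ccoc1)CCC[C@@H](C(=O)O)CCC=C(C)C
F7 | step 12 | allyl (2S,6R)-2-[3-(furan-3-yl)propyl]-6-(methoxycarbonyl)-10-methylundec-9-enoate | C=CCOC(=O)[C@H](CCCc1ccoc1)CCC[C@@H](C(=O)OC)CCC=C(C)C
F0 | step 10 | none | none
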